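**Retrosynthetic overview**

1. The C3 ester is disconnected last: a Still–Gennari olefination joins the C3 phosphonoacetate of the decalin to (R)-3-(angeloyloxy)butanal, with the 8,9-diol masked as an acetonide.
2. The 8β,9β-diol comes from the C8 ketone of a cis-decalone by C9 enolate hydroxylation and equatorial hydride delivery.
3. Key disconnection: ring B (C5–C6–C7–C8–C9–C10) carries oxygen on C8 and an isopropenyl group on C7, 1,3 to the quaternary C5. C5–C6–C7 can therefore be a trans-vinylcyclopropane (the isopropenyl group is its vinyl handle), C9=C10 a tethered terminal alkene and C8 carbon monoxide; a rhodium-catalysed carbonylative (3+2+1) cycloaddition forms C5–C10, C8–C9 and C7–C8.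
4. Ring order: ring A closes first (alkene insertion, C5–C10) and ring B second (CO insertion and acyl–allyl coupling, C7–C8), both in the same operation.
5. The ene-vinylcyclopropane is built from pent-4-enal by syn SE2' propargylation (C3, C4), carboalumination–acylation, CBS reduction, hydroxyl-directed cyclopropanation (C5) and Wittig methylenation.

Key step: step 10

Remark on the chemistry: from step 10 on, compounds are named with eremophilane numbering (ring A = C1–C5 and C10, ring B = C5–C10, isopropenyl = C11–C13, C14 on C5, C15 on C4); phosphonoacetic acid 19 is taken as a purchasable reagent.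

**Step 1**
Reactants: 1 (R)-but-3-yn-2-ol
Product: 2 (R)-but-3-yn-2-yl methanesulfonate
Conditions: MsCl, Et3N, CH2Cl2, −78 to 0 °C
Reagents that add atoms: methanesulfonyl chloride, CS(=O)(=O)Cl
Why: Mesylation of the secondary propargylic alcohol does not touch the stereocentre and provides the leaving group for the SN2' stannylation.

**Step 2**
Reactants: 2 (R)-but-3-yn-2-yl methanesulfonate
Product: 3 (P)-tributyl(buta-1,2-dien-1-yl)stannane
Conditions: Bu3SnH, LiN(i-Pr)2, THF, 0 °C; CuBr·SMe2, −78 °C; then 2, −78 °C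
Reagents that add atoms: tributylstannyllithium (made in the flask from tributyltin hydride), [Li][Sn](CCCC)(CCCC)CCCC
Why: The stannylcopper reagent displaces the mesylate in an anti SN2' substitution, so the central chirality of 2 should be transferred into the axial chirality of the allene.

**Step 3**
Reactants: 3 (P)-tributyl(buta-1,2-dien-1-yl)stannane; 4 pent-4-enal
Product: 5 (3R,4R)-3-methyloct-7-en-1-yn-4-ol
Conditions: BF3·OEt2, CH2Cl2, −78 °C
Reagents that add atoms: none
Why: The BF3-promoted SE2' propargylation runs through an open transition state with attack anti to tin, so C4 is fixed by the allene and the synclinal approach to the aldehyde should favour the syn adduct (C3).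

**Step 4**
Reactants: 5 (3R,4R)-3-methyloct-7-en-1-yn-4-ol
Product: 6 tert-butyldimethyl{[(3R,4R)-3-methyloct-7-en-1-yn-4-yl]oxy}silane
Conditions: TBSOTf, 2,6-lutidine, CH2Cl2, −78 to 0 °C
Reagents that add atoms: tert-butyldimethylsilyl trifluoromethanesulfonate, CC(C)(C)[Si](C)(C)OS(=O)(=O)C(F)(F)F
Why: Silylation of the secondary alcohol gives an ether that should survive organoaluminium, zinc carbenoid, rhodium/CO, amide base and borohydride and is removable with fluoride.

**Step 5**
Reactants: 6 tert-butyldimethyl{[(3R,4R)-3-methyloct-7-en-1-yn-4-yl]oxy}silane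
Product: 8 (3E,5R,6R)-6-[(tert-butyldimethylsilyl)oxy]-4,5-dimethyldeca-3,9-dien-2-one, via alkenyldimethylalane 7 (not isolated)
Conditions: Me3Al, Cp2ZrCl2, ClCH2CH2Cl, 0 °C to rt; excess Me3Al removed in vacuo; then CH3COCl, Pd(PPh3)4 (cat.), THF, 0 °C
Reagents that add atoms: trimethylaluminium, C[Al](C)C; acetyl chloride, CC(=O)Cl
Why: The zirconium-catalysed Negishi carboalumination adds Me and Al syn across the terminal alkyne with Me on the internal carbon, and palladium-catalysed acylation of the alkenyl–Al bond with retention fixes the E geometry (acetyl trans to C4).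

**Step 6**
Reactants: 8 (3E,5R,6R)-6-[(tert-butyldimethylsilyl)oxy]-4,5-dimethyldeca-3,9-dien-2-one
Product: 9 (2S,3E,5R,6R)-6-[(tert-butyldimethylsilyl)oxy]-4,5-dimethyldeca-3,9-dien-2-ol
Conditions: (R)-2-methyl-CBS-oxazaborolidine (20 mol %), catecholborane, toluene, −78 °C
Reagents that add atoms: none
Why: In the Corey–Bakshi–Shibata reduction the alkenyl group acts as the large and methyl as the small ketone substituent, so the (R)-catalyst should give the (S)-carbinol, and catecholborane at −78 °C should leave the terminal alkene alone.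

**Step 7**
Reactants: 9 (2S,3E,5R,6R)-6-[(tert-butyldimethylsilyl)oxy]-4,5-dimethyldeca-3,9-dien-2-ol
Product: 10 (1S)-1-[(1S,2R)-2-[(2R,3R)-3-[(tert-butyldimethylsilyl)oxy]hept-6-en-2-yl]-2-methylcyclopropyl]ethan-1-ol
Conditions: Et2Zn, CH2I2, CH2Cl2, −10 to 0 °C
Reagents that add atoms: diiodomethane, ICI
Why: In this hydroxyl-directed Simmons–Smith cyclopropanation (Furukawa reagent), A(1,3) strain with the cis methyl group holds the carbinol C–H in the alkene plane, so the zinc alkoxide should deliver CH2 to one face only; the E alkene gives the trans cyclopropane and sets C5, and the unactivated terminal alkene reacts far more slowly.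

**Step 8**
Reactants: 10 (1S)-1-[(1S,2R)-2-[(2R,3R)-3-[(tert-butyldimethylsilyl)oxy]hept-6-en-2-yl]-2-methylcyclopropyl]ethan-1-ol
Product: 11 1-[(1S,2R)-2-[(2R,3R)-3-[(tert-butyldimethylsilyl)oxy]hept-6-en-2-yl]-2-methylcyclopropyl]ethan-1-one
Conditions: Dess–Martin periodinane, NaHCO3, CH2Cl2, rt
Reagents that add atoms: none
Why: Dess–Martin oxidation of the carbinol that has done its directing work gives the cyclopropyl methyl ketone under buffered, non-epimerising conditions.

**Step 9**
Reactants: 11 1-[(1S,2R)-2-[(2R,3R)-3-[(tert-butyldimethylsilyl)oxy]hept-6-en-2-yl]-2-methylcyclopropyl]ethan-1-one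
Product: 12 tert-butyldimethyl{[(5R,6R)-6-[(1S,2R)-1-methyl-2-(prop-1-en-2-yl)cyclopropyl]hept-1-en-5-yl]oxy}silane
Conditions: Ph3PCH3Br, KOt-Bu, THF, 0 °C to rt
Reagents that add atoms: methyltriphenylphosphonium bromide, C[P+](c1ccccc1)(c1ccccc1)c1ccccc1.[Br-]
Why: Wittig methylenation turns the acetyl group into the isopropenyl group and thereby creates the trans-vinylcyclopropane; the trans ketone is the thermodynamic isomer, so the basic ylide should not scramble it.

**Step 10**
Reactants: 12 tert-butyldimethyl{[(5R,6R)-6-[(1S,2R)-1-methyl-2-(prop-1-en-2-yl)cyclopropyl]hept-1-en-5-yl]oxy}silane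
Product: 13 (3R,4R,5S,7R,10R)-3-[(tert-butyldimethylsilyl)oxy]eremophil-11-en-8-one (cis-fused)
Conditions: [Rh(CO)2Cl]2 (5 mol %), CO (0.2 atm) in N2 (1 atm total), toluene (0.02 M), 90 °C
Reagents that add atoms: carbon monoxide, [C-]#[O+]
Why: Proposed new method: monovalent rhodium should insert into the strained C5–C7 cyclopropane bond, which the isopropenyl group turns into a σ-alkyl/π-allyl rhodacycle; the tethered C9=C10 alkene then inserts into Rh–C5 (forming C5–C10), CO inserts into the new Rh–C9 bond (C8), and acyl–allyl reductive elimination at the internal allyl terminus forms C7–C8. The closest known reaction types are the rhodium-catalysed carbonylative (3+2)+1 cycloaddition of 1-ene-vinylcyclopropanes with CO and the (3+2) cycloaddition of trans-2-ene-vinylcyclopropanes, whose elementary steps are combined here on a 2-ene substrate with a four-carbon tether. Ring A closes by 6-exo migratory insertion and ring B by reductive elimination from a seven-membered acyl(allyl)rhodacycle, its six carbons being three cyclopropane carbons, two alkene carbons and CO. C5 is carried over from the cyclopropane with retention (oxidative addition and migratory insertion both retain); C10 follows from the syn-coplanar insertion, in which C6 and C9 are both held on rhodium while C1 must stay next to C4, which only the cis ring fusion allows; C7 is expected with the isopropenyl group equatorial, the arrangement that also wins on equilibration next to the C8 ketone. The step needs cleavage of C5–C7 instead of C6–C7 (only the Rh–C5 alkyl can reach the alkene), CO uptake faster than direct C9–C7 coupling to a hydrindane (low but constant CO pressure), and alkene insertion faster than β-hydride loss from C6 (intramolecular alkene, dilute solution).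

**Step 11**
Reactants: 13 (3R,4R,5S,7R,10R)-3-[(tert-butyldimethylsilyl)oxy]eremophil-11-en-8-one
Product: 15 (3R,4R,5R,7R,9R,10S)-3-[(tert-butyldimethylsilyl)oxy]-9-hydroxyeremophil-11-en-8-one, via potassium enolate 14 (not isolated)
Conditions: KN(SiMe3)2, THF, −78 °C; then 2-(phenylsulfonyl)-3-phenyloxaziridine, −78 °C; AcOH quench
Reagents that add atoms: 2-(phenylsulfonyl)-3-phenyloxaziridine (Davis oxaziridine), O=S(=O)(N1OC1c1ccccc1)c1ccccc1
Why: Kinetic deprotonation by the hindered amide should occur at the C9 methylene and not at the substituted C7, and Davis hydroxylation of the enolate from the convex β face of the cis-decalin (away from the axial C5–C4 bond) should give the equatorial 9β-alcohol.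

**Step 12**
Reactants: 15 (3R,4R,5R,7R,9R,10S)-3-[(tert-butyldimethylsilyl)oxy]-9-hydroxyeremophil-11-en-8-one
Product: 16 (3R,4R,5R,7R,8S,9R,10S)-3-[(tert-butyldimethylsilyl)oxy]eremophil-11-ene-8,9-diol
Conditions: LiBH(s-Bu)3 (3 equiv), THF, −78 °C; then aq NaOH
Reagents that add atoms: none
Why: In this substrate-controlled hydride reduction the bulky trialkylborohydride should attack the C8 ketone along the equatorial trajectory between its two equatorial neighbours, so the new hydroxyl is axial (8β) and cis to the 9β-hydroxyl.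

**Step 13**
Reactants: 16 (3R,4R,5R,7R,8S,9R,10S)-3-[(tert-butyldimethylsilyl)oxy]eremophil-11-ene-8,9-diol
Product: 17 (3R,4R,5R,7R,8S,9R,10S)-3-[(tert-butyldimethylsilyl)oxy]-8,9-(isopropylidenedioxy)eremophil-11-ene
Conditions: Me2C(OMe)2, PPTS (cat.), CH2Cl2, rt
Reagents that add atoms: 2,2-dimethoxypropane, COC(C)(C)OC
Why: Acetal exchange on the cis (axial/equatorial) 1,2-diol gives the five-membered acetonide under acid mild enough for the silyl ether and the isopropenyl group.

**Step 14**
Reactants: 17 (3R,4R,5R,7R,8S,9R,10S)-3-[(tert-butyldimethylsilyl)oxy]-8,9-(isopropylidenedioxy)eremophil-11-ene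
Product: 18 (3R,4R,5R,7R,8S,9R,10S)-8,9-(isopropylidenedioxy)eremophil-11-en-3-ol
Conditions: Bu4NF, THF, 40 °C
Reagents that add atoms: none
Why: Fluoride-induced desilylation frees only the C3 hydroxyl, since the acetonide is inert to fluoride.

**Step 15**
Reactants: 18 (3R,4R,5R,7R,8S,9R,10S)-8,9-(isopropylidenedioxy)eremophil-11-en-3-ol; 19 2-[bis(2,2,2-trifluoroethoxy)phosphoryl]acetic acid
Product: 20 (3R,4R,5R,7R,8S,9R,10S)-8,9-(isopropylidenedioxy)eremophil-11-en-3-yl 2-[bis(2,2,2-trifluoroethoxy)phosphoryl]acetate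
Conditions: DCC, DMAP (cat.), CH2Cl2, 0 °C to rt
Reagents that add atoms: none
Why: Steglich esterification of the equatorial secondary alcohol installs the olefination handle without putting a pre-formed Z-enoate at risk of isomerisation.

**Step 16**
Reactants: 21 (R)-pent-4-en-2-ol; 22 angelic acid
Product: 24 (R)-pent-4-en-2-yl (Z)-2-methylbut-2-enoate, via mixed anhydride 23 (not isolated)
Conditions: 2,4,6-Cl3C6H2COCl, Et3N, toluene, rt; then 21, 75 °C
Reagents that add atoms: none
Why: Yamaguchi esterification through the hindered mixed anhydride acylates the secondary alcohol without a nucleophilic catalyst, which should keep Z-to-E isomerisation of the angelate low.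

**Step 17**
Reactants: 24 (R)-pent-4-en-2-yl (Z)-2-methylbut-2-enoate
Product: 26 (R)-4-oxobutan-2-yl (Z)-2-methylbut-2-enoate, via vicinal diol 25 (not isolated)
Conditions: OsO4 (cat.), NaIO4, 2,6-lutidine, dioxane/H2O, rt
Reagents that add atoms: osmium tetroxide, O=[Os](=O)(=O)=O; sodium periodate, [Na+].[O-]I(=O)(=O)=O
Why: In the Lemieux–Johnson cleavage the electron-rich monosubstituted alkene is dihydroxylated much faster than the electron-poor trisubstituted angelate double bond, and periodate cleaves the diol to the aldehyde.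

**Step 18**
Reactants: 20 (3R,4R,5R,7R,8S,9R,10S)-8,9-(isopropylidenedioxy)eremophil-11-en-3-yl 2-[bis(2,2,2-trifluoroethoxy)phosphoryl]acetate; 26 (R)-4-oxobutan-2-yl (Z)-2-methylbut-2-enoate
Product: 28 (3R,4R,5R,7R,8S,9R,10S)-8,9-(isopropylidenedioxy)eremophil-11-en-3-yl (2Z,5R)-5-{[(2Z)-2-methylbut-2-enoyl]oxy}hex-2-enoate, via potassium phosphonate 27 (not isolated)
Conditions: KN(SiMe3)2, 18-crown-6, THF, −78 °C; then 26, −78 °C
Reagents that add atoms: none
Why: The Still–Gennari variant of the Horner–Wadsworth–Emmons olefination eliminates quickly from the kinetic adduct under dissociating conditions and should give the Z-enoate, while the weakly basic phosphonate anion at −78 °C should not eliminate the β-acyloxy group of 26.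

**Step 19**
Reactants: 28 (3R,4R,5R,7R,8S,9R,10S)-8,9-(isopropylidenedioxy)eremophil-11-en-3-yl (2Z,5R)-5-{[(2Z)-2-methylbut-2-enoyl]oxy}hex-2-enoate
Product: 29 (3R,4R,5R,7R,8S,9R,10S)-8,9-dihydroxyeremophil-11-en-3-yl (2Z,5R)-5-{[(2Z)-2-methylbut-2-enoyl]oxy}hex-2-enoate (CNP0395983.1)
Conditions: AcOH/H2O (4:1), 40 °C
Reagents that add atoms: none
Why: Acid-catalysed acetal hydrolysis frees the cis-diol under conditions that should leave both conjugated esters, their Z geometry and the isopropenyl group untouched.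

**Compound list**

1 | (R)-but-3-yn-2-ol | C#C[C@@H](C)O | starting material
2 | (R)-but-3-yn-2-yl methanesulfonate | C#C[C@@H](C)OS(C)(=O)=O | intermediate
3 | (P)-tributyl(buta-1,2-dien-1-yl)stannane | CC=[C@@]=C[Sn](CCCC)(CCCC)CCCC | intermediate
4 | pent-4-enal | C=CCCC=O | starting material
5 | (3R,4R)-3-methyloct-7-en-1-yn-4-ol | C#C[C@@H](C)[C@H](O)CCC=C | intermediate
6 | tert-butyldimethyl{[(3R,4R)-3-methyloct-7-en-1-yn-4-yl]oxy}silane | C#C[C@@H](C)[C@H](O[Si](C)(C)C(C)(C)C)CCC=C | intermediate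
7 | {(1E,3R,4R)-4-[(tert-butyldimethylsilyl)oxy]-2,3-dimethylocta-1,7-dien-1-yl}dimethylalane | C[Al](C)/C=C(\C)[C@@H](C)[C@H](O[Si](C)(C)C(C)(C)C)CCC=C | intermediate
8 | (3E,5R,6R)-6-[(tert-butyldimethylsilyl)oxy]-4,5-dimethyldeca-3,9-dien-2-one | CC(=O)/C=C(\C)[C@@H](C)[C@H](O[Si](C)(C)C(C)(C)C)CCC=C | intermediate
9 | (2S,3E,5R,6R)-6-[(tert-butyldimethylsilyl)oxy]-4,5-dimethyldeca-3,9-dien-2-ol | C[C@H](O)/C=C(\C)[C@@H](C)[C@H](O[Si](C)(C)C(C)(C)C)CCC=C | intermediate
10 | (1S)-1-[(1S,2R)-2-[(2R,3R)-3-[(tert-butyldimethylsilyl)oxy]hept-6-en-2-yl]-2-methylcyclopropyl]ethan-1-ol | C[C@H](O)[C@H]1C[C@]1(C)[C@@H](C)[C@H](O[Si](C)(C)C(C)(C)C)CCC=C | intermediate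
11 | 1-[(1S,2R)-2-[(2R,3R)-3-[(tert-butyldimethylsilyl)oxy]hept-6-en-2-yl]-2-methylcyclopropyl]ethan-1-one | CC(=O)[C@H]1C[C@]1(C)[C@@H](C)[C@H](O[Si](C)(C)C(C)(C)C)CCC=C | intermediate
12 | tert-butyldimethyl{[(5R,6R)-6-[(1S,2R)-1-methyl-2-(prop-1-en-2-yl)cyclopropyl]hept-1-en-5-yl]oxy}silane | C=C(C)[C@H]1C[C@]1(C)[C@@H](C)[C@H](O[Si](C)(C)C(C)(C)C)CCC=C | intermediate
13 | (3R,4R,5S,7R,10R)-3-[(tert-butyldimethylsilyl)oxy]eremophil-11-en-8-one | C=C(C)[C@H]1C[C@@]2(C)[C@H](CC[C@@H](O[Si](C)(C)C(C)(C)C)[C@@H]2C)CC1=O | intermediate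
14 | potassium C8(9)-enolate of 13 | C=C(C)[C@H]1C[C@@]2(C)[C@H](CC[C@@H](O[Si](C)(C)C(C)(C)C)[C@@H]2C)C=C1[O-].[K+] | intermediate
15 | (3R,4R,5R,7R,9R,10S)-3-[(tert-butyldimethylsilyl)oxy]-9-hydroxyeremophil-11-en-8-one | C=C(C)[C@H]1C[C@@]2(C)[C@H](CC[C@@H](O[Si](C)(C)C(C)(C)C)[C@@H]2C)[C@@H](O)C1=O | intermediate
16 | (3R,4R,5R,7R,8S,9R,10S)-3-[(tert-butyldimethylsilyl)oxy]eremophil-11-ene-8,9-diol | C=C(C)[C@H]1C[C@@]2(C)[C@H](CC[C@@H](O[Si](C)(C)C(C)(C)C)[C@@H]2C)[C@@H](O)[C@H]1O | intermediate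
17 | (3R,4R,5R,7R,8S,9R,10S)-3-[(tert-butyldimethylsilyl)oxy]-8,9-(isopropylidenedioxy)eremophil-11-ene | C=C(C)[C@H]1C[C@@]2(C)[C@H](CC[C@@H](O[Si](C)(C)C(C)(C)C)[C@@H]2C)[C@H]3OC(C)(C)O[C@@H]13 | intermediate
18 | (3R,4R,5R,7R,8S,9R,10S)-8,9-(isopropylidenedioxy)eremophil-11-en-3-ol | C=C(C)[C@H]1C[C@@]2(C)[C@H](CC[C@@H](O)[C@@H]2C)[C@H]3OC(C)(C)O[C@@H]13 | intermediate
19 | 2-[bis(2,2,2-trifluoroethoxy)phosphoryl]acetic acid | OC(=O)CP(=O)(OCC(F)(F)F)OCC(F)(F)F | starting material
20 | (3R,4R,5R,7R,8S,9R,10S)-8,9-(isopropylidenedioxy)eremophil-11-en-3-yl 2-[bis(2,2,2-trifluoroethoxy)phosphoryl]acetate | C=C(C)[C@H]1C[C@@]2(C)[C@H](CC[C@@H](OC(=O)CP(=O)(OCC(F)(F)F)OCC(F)(F)F)[C@@H]2C)[C@H]3OC(C)(C)O[C@@H]13 | intermediate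
21 | (R)-pent-4-en-2-ol | C=CC[C@@H](C)O | starting material
22 | angelic acid, (Z)-2-methylbut-2-enoic acid | C/C=C(/C)C(O)=O | starting material
23 | (Z)-2-methylbut-2-enoic 2,4,6-trichlorobenzoic anhydride | C/C=C(/C)C(=O)OC(=O)c1c(Cl)cc(Cl)cc1Cl | intermediate
24 | (R)-pent-4-en-2-yl (Z)-2-methylbut-2-enoate | C=CC[C@@H](C)OC(=O)/C(C)=C\C | intermediate
25 | (2R)-4,5-dihydroxypentan-2-yl (Z)-2-methylbut-2-enoate (both C4 epimers) | OCC(O)C[C@@H](C)OC(=O)/C(C)=C\C | intermediate
26 | (R)-4-oxobutan-2-yl (Z)-2-methylbut-2-enoate | O=CC[C@@H](C)OC(=O)/C(C)=C\C | intermediate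
27 | potassium salt of the phosphonate carbanion of 20 | C=C(C)[C@H]1C[C@@]2(C)[C@H](CC[C@@H](OC(=O)[CH-]P(=O)(OCC(F)(F)F)OCC(F)(F)F)[C@@H]2C)[C@H]3OC(C)(C)O[C@@H]13.[K+] | intermediate
28 | (3R,4R,5R,7R,8S,9R,10S)-8,9-(isopropylidenedioxy)eremophil-11-en-3-yl (2Z,5R)-5-{[(2Z)-2-methylbut-2-enoyl]oxy}hex-2-enoate | C=C(C)[C@H]1C[C@@]2(C)[C@H](CC[C@@H](OC(=O)/C=C\C[C@@H](C)OC(=O)/C(C)=C\C)[C@@H]2C)[C@H]3OC(C)(C)O[C@@H]13 | intermediate
29 | (3R,4R,5R,7R,8S,9R,10S)-8,9-dihydroxyeremophil-11-en-3-yl (2Z,5R)-5-{[(2Z)-2-methylbut-2-enoyl]oxy}hex-2-enoate (CNP0395983.1) | C=C(C)[C@H]1C[C@@]2(C)[C@H](CC[C@@H](OC(=O)/C=C\C[C@@H](C)OC(=O)/C(C)=C\C)[C@@H]2C)[C@@H](O)[C@H]1O | target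

**Step count and risks**

Total step count: 19. Longest linear sequence: 17 (steps 1–15, 18, 19).

Steps most likely to fail:

1. Step 10 (proposed new method). The rhodacycle may lose a β-hydrogen from C6 and open to a diene before the alkene inserts. It may also couple C9 with C7 without taking up CO, or the six-membered tether may insert with the wrong ring fusion. The fallback uses known chemistry, sets out from 6 and comes back to the route at 13. Bromoboration of the alkyne with 9-bromo-9-borabicyclo[3.3.1]nonane and protonolysis with AcOH should give {[(5R,6S)-7-bromo-6-methylocta-1,7-dien-5-yl]oxy}(tert-butyl)dimethylsilane F1. Lithium–bromine exchange (t-BuLi), transmetalation with ZnBr2 and Pd(PPh3)4-catalysed coupling with prenyl bromide should give tert-butyl{[(5R,6R)-6,10-dimethyl-7-methylideneundeca-1,9-dien-5-yl]oxy}dimethylsilane F2. Cross-metathesis of the monosubstituted alkene with crotonaldehyde (second-generation Hoveyda–Grubbs catalyst) should give (2E,6R,7R)-6-[(tert-butyldimethylsilyl)oxy]-7,11-dimethyl-8-methylidenedodeca-2,10-dienal F3. A hydrogen-atom-transfer Giese cyclisation (Fe(acac)3, PhSiH3, EtOH/ethylene glycol, 60 °C) turns the 1,1-disubstituted alkene into the tertiary C5 radical, which closes 6-exo onto the enal (C5–C10). After separation of ring-fusion isomers this should give 2-[(1R,2S,3R,4R)-4-[(tert-butyldimethylsilyl)oxy]-2,3-dimethyl-2-(3-methylbut-2-en-1-yl)cyclohexyl]acetaldehyde F4. A Me2AlCl-promoted carbonyl-ene cyclisation of the aldehyde onto the prenyl group (C7–C8, isopropenyl) should give (3R,4R,5S,7R,8S,10R)-3-[(tert-butyldimethylsilyl)oxy]eremophil-11-en-8-ol F5. Dess–Martin oxidation of F5 gives 13.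

2. Step 11. Deprotonation may take place at C7 instead of C9, the isopropenyl double bond may then move into conjugation with the ketone, and the oxidant may attack the concave face. The fallback sets out from 13 and comes back at 15. It avoids strong base through enamine catalysis: L-proline-catalysed α-aminoxylation with nitrosobenzene (DMSO, rt) engages only the methylene side and should give (3R,4R,5R,7R,9R,10S)-9-(anilinooxy)-3-[(tert-butyldimethylsilyl)oxy]eremophil-11-en-8-one F6. Cleavage of the N–O bond with Zn in AcOH/THF gives 15.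

3. Step 3. Facial discrimination at the unbranched aldehyde in the open transition state may be poor (syn/anti mixture), and the allenylstannane may racemise or protodestannylate. The fallback sets out from 4 and comes back at 6, with auxiliary control in place of the SE2' reaction. A boron-mediated Evans syn aldol of 4 with (S)-4-benzyl-3-propionyloxazolidin-2-one (Bu2BOTf, i-Pr2NEt, CH2Cl2, −78 °C) should give (S)-4-benzyl-3-[(2S,3R)-3-hydroxy-2-methylhept-6-enoyl]oxazolidin-2-one F7. Silylation (TBSOTf, 2,6-lutidine) gives (S)-4-benzyl-3-[(2S,3R)-3-[(tert-butyldimethylsilyl)oxy]-2-methylhept-6-enoyl]oxazolidin-2-one F8. Reductive removal of the auxiliary with LiBH4 gives (2R,3R)-3-[(tert-butyldimethylsilyl)oxy]-2-methylhept-6-en-1-ol F9. Dess–Martin oxidation gives (2S,3R)-3-[(tert-butyldimethylsilyl)oxy]-2-methylhept-6-enal F10. Ohira–Bestmann homologation (dimethyl (1-diazo-2-oxopropyl)phosphonate, K2CO3, MeOH) of F10 gives 6.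

**Further compounds**

F1 | step 10 | {[(5R,6S)-7-bromo-6-methylocta-1,7-dien-5-yl]oxy}(tert-butyl)dimethylsilane | C=C(Br)[C@@H](C)[C@H](O[Si](C)(C)C(C)(C)C)CCC=C
F2 | step 10 | tert-butyl{[(5R,6R)-6,10-dimethyl-7-methylideneundeca-1,9-dien-5-yl]oxy}dimethylsilane | CC(C)=CCC(=C)[C@@H](C)[C@H](O[Si](C)(C)C(C)(C)C)CCC=C
F3 | step 10 | (2E,6R,7R)-6-[(tert-butyldimethylsilyl)oxy]-7,11-dimethyl-8-methylidenedodeca-2,10-dienal | CC(C)=CCC(=C)[C@@H](C)[C@H](O[Si](C)(C)C(C)(C)C)CC/C=C/C=O
F4 | step 10 | 2-[(1R,2S,3R,4R)-4-[(tert-butyldimethylsilyl)oxy]-2,3-dimethyl-2-(3-methylbut-2-en-1-yl)cyclohexyl]acetaldehyde | CC(C)=CC[C@@]1(C)[C@H](CC[C@@H](O[Si](C)(C)C(C)(C)C)[C@@H]1C)CC=O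
F5 | step 10 | (3R,4R,5S,7R,8S,10R)-3-[(tert-butyldimethylsilyl)oxy]eremophil-11-en-8-ol | C=C(C)[C@H]1C[C@@]2(C)[C@H](CC[C@@H](O[Si](C)(C)C(C)(C)C)[C@@H]2C)C[C@@H]1O
F6 | step 11 | (3R,4R,5R,7R,9R,10S)-9-(anilinooxy)-3-[(tert-butyldimethylsilyl)oxy]eremophil-11-en-8-one | C=C(C)[C@H]1C[C@@]2(C)[C@H](CC[C@@H](O[Si](C)(C)C(C)(C)C)[C@@H]2C)[C@@H](ONc2ccccc2)C1=O
F7 | step 3 | (S)-4-benzyl-3-[(2S,3R)-3-hydroxy-2-methylhept-6-enoyl]oxazolidin-2-one | O=C(N1[C@@H](Cc2ccccc2)COC1=O)[C@@H](C)[C@H](O)CCC=C
F8 | step 3 | (S)-4-benzyl-3-[(2S,3R)-3-[(tert-butyldimethylsilyl)oxy]-2-methylhept-6-enoyl]oxazolidin-2-one | O=C(N1[C@@H](Cc2ccccc2)COC1=O)[C@@H](C)[C@H](O[Si](C)(C)C(C)(C)C)CCC=C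
F9 | step 3 | (2R,3R)-3-[(tert-butyldimethylsilyl)oxy]-2-methylhept-6-en-1-ol | OC[C@@H](C)[C@H](O[Si](C)(C)C(C)(C)C)CCC=C
F10 | step 3 | (2S,3R)-3-[(tert-butyldimethylsilyl)oxy]-2-methylhept-6-enal | O=C[C@@H](C)[C@H](O[Si](C)(C)C(C)(C)C)CCC=C
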